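The numbers in the tables were generated by integration from invented constants, and the scatter is random.

The product made in the gamma flask by 4.00 h outweighed the initiator charged, by a factor of 14.2. I therefore took the gamma run for a chain, and I watched the product.

- gamma: starting material 0.050 M; partner 0.090 M; initiator 0.60 mM; the very flask that is asked about, followed so far
- flask: starting material 0.050 M; partner 0.0900 M; initiator 0.60 mM; time 30 h

gamma run (percent of the starting material charged)

| time / h | product / % |
|---|---|
| 0.500 | 2.9 |
| 1.00 | 4.4 |
| 1.50 | 6.6 |
| 2.00 | 9.2 |
| 2.50 | 11.3 |
| 3.00 | 13.4 |
| 4.00 | 17.0 |

(standard deviation of a reading: 0.5 percentage points)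



1. amount of product in percent of the starting material charged, at 3.0 h, 10 h, 20 h and 30 h

The bench rule is to divide yield by time and keep that slope. For the gamma flask I got 0.0425 h⁻¹ of the charge. But that line reaches the whole charge at 23.5 h, sooner than the asked 30 h. Slope times 30 h is 1.28, and a charge allows 1. The rule had to stop before the end of the gamma flask.

So I replaced the curve by its mean. I assumed one starting material per product and one partner per product, which made the starting material the limiting reagent, because [partner] was charged at 1.80 times [starting material]. On that assumption, the starting material over the first 4.00 h averaged about 91.5% of its charge. Slope over that mean gave k, the share of the remaining starting material turned into product per hour: 0.0464 h⁻¹. This is a reading, and its last point carries a scatter of 0.5 percentage points on 17.0%. The mean cost little: at three digits it gave 0.0464 h⁻¹, and the exact logarithm gave 0.0466 h⁻¹.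

I held k constant. My reckoning for the gamma flask was then 13.0%, 37.2%, 60.5% and 75.1%, with a half-life of 14.9 h. That half-life was the thing to watch.

The forecast read 13.3%, 34%, 52% and 62%, “with wide uncertainty at long times”, and its last value stood below mine.

The gamma flask gave 13.1%, 37.3%, 60.7% and 75.4%.

    starting material + initiating radical → capped initiator + first chain carrier (k = 2.70 × 10⁶ L mol⁻¹ s⁻¹)
    2 second chain carrier → ended chains (k = 1.80 × 10⁸ L mol⁻¹ s⁻¹)
    initiator → 2 initiating radical (k = 9.40 × 10⁻⁵ h⁻¹)
    partner + first chain carrier → product + second chain carrier (k = 5.50 × 10⁵ L mol⁻¹ s⁻¹)
    starting material + second chain carrier → by-product + first chain carrier (k = 44000 L mol⁻¹ s⁻¹)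

At the charged amounts of the gamma flask, a first chain carrier met partner at 49500 s⁻¹, and a second chain carrier met starting material at 2200 s⁻¹. The second chain carrier was the resting state, at 2.95 × 10⁻¹⁰ M after 3.00 h and 2.95 × 10⁻¹⁰ M after 30.0 h, and the loss of starting material ran pseudo-first-order: 49.6% of the starting material stood at 15.0 h, against my half-life of 14.9 h. In the thin run, diluted 2-fold, product stood at 62.9% after 30 h, which reads as a k of 0.0330 h⁻¹, my k divided by 1.41.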